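**Retrosynthetic overview**
- Target ⇒ its C3/C3' bis-epimer (trans,trans). The two lactone α-centres are set last by double enolisation and kinetic protonation, so only the two diarylmethine centres (C4, C4') have to be carried through.
- Ring B (tetrahydroxy dihydrocoumarin) ⇒ lactonisation after demethylation of a pentamethoxyphenyl acid.
- Ring A and both diarylmethine C–C bonds ⇒ one-pot sequential Friedel–Crafts capture of the two masked p-quinone methides of the 8–8' dilactone of p-coumaric acid, first by pentamethoxybenzene, then by phloroglucinol.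
- Dilactone ⇒ oxidative 8–8' dimerisation/double lactonisation of p-coumaric acid, resolved by chiral SFC.
- Ring order: bis-γ-lactone (sacrificial) → dihydrocoumarin ring A → dihydrocoumarin ring B.

Assumption: pentamethoxybenzene is taken as a catalogue chemical; C3/C4 refer to ring A (5,7-dihydroxy lactone) and C3'/C4' to ring B (5',6',7',8'-tetrahydroxy lactone).

**Step 1**
Reactants: 1 p-coumaric acid, (E)-3-(4-hydroxyphenyl)prop-2-enoic acid (2 molecules per product)
Product: 2 rac-(3R*,3aR*,6R*,6aR*)-3,6-bis(4-hydroxyphenyl)tetrahydrofuro[3,4-c]furan-1,4-dione (cis-fused bis-γ-lactone, both aryl groups exo)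
Conditions: FeCl3·6H2O (1.1 equiv per 1), acetone/H2O (1:3), N2, rt, 16 h
Reagents that add atoms: none
Why: Trivalent iron oxidises the phenol to a phenoxyl radical whose 8–8' radical dimerisation gives a bis-p-quinone methide that the two carboxylic acids trap (oxidative phenol coupling with double lactonisation, the classical dehydrodimerisation of hydroxycinnamic acids); only the racemic bis-quinone methide can close to the cis-fused bicycle and the aryl groups take the convex positions, so a single racemic diastereomer is expected, in modest yield beside 8–5 and 8–O–4 dimers.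

**Step 2**
Reactants: 2 racemic dilactone
Product: 3 (3S,3aS,6S,6aS)-3,6-bis(4-hydroxyphenyl)tetrahydrofuro[3,4-c]furan-1,4-dione
Conditions: preparative chiral SFC, immobilised cellulose tris(3,5-dichlorophenylcarbamate) phase, CO2/i-PrOH (7:3), 35 °C
Reagents that add atoms: none
Why: Chromatographic resolution of enantiomers on a chiral stationary phase; no stereocentre is formed, and the (3S,3aS,6S,6aS) enantiomer is identified by ECD and anomalous-dispersion crystallography.

**Step 3**
Reactants: 3 (3S,3aS,6S,6aS)-dilactone; 4 pentamethoxybenzene; 5 phloroglucinol (benzene-1,3,5-triol)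
Product: 8 (2R,3R)-2-[(3R,4R)-5,7-dihydroxy-4-(4-hydroxyphenyl)-2-oxo-3,4-dihydro-2H-chromen-3-yl]-3-(4-hydroxyphenyl)-3-(pentamethoxyphenyl)propanoic acid, via lactone acid 6 (not isolated), via seco diacid 7 (not isolated)
Conditions: CF3SO3H (10 mol %), HFIP/CH2Cl2 (4:1), 4 (0.95 equiv) added over 2 h at −20 °C; then 5 (5 equiv), 0 → 40 °C, Ar
Reagents that add atoms: none
Why: Proposed new method: CF3SO3H in HFIP ionises the strained p-hydroxybenzylic lactone C–O bonds of 3 to p-quinone methide/benzylic cation ion pairs (the first ionisation should be faster than the second because it releases the bicyclic strain), which are captured in Friedel–Crafts alkylations first by 4 and then by 5, each arene entering anti to the departing carboxylate and to the bulky neighbouring carbon (Felkin-type 1,2-induction, net inversion) so that both new diarylmethine centres are R, after which an ortho-hydroxyl of the phloroglucinol unit lactonises onto the adjacent carboxylic acid to close ring A; the closest known reaction type is the acid/HFIP-promoted Friedel–Crafts benzylation of electron-rich arenes through p-quinone methides followed by phenol lactonisation to 4-aryl-dihydrocoumarins.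

**Step 4**
Reactants: 8 ring-A lactone acid
Product: 10 (3R,3'R,4R,4'R)-5,5',6',7,7',8'-hexahydroxy-4,4'-bis(4-hydroxyphenyl)-3,3',4,4'-tetrahydro-2H,2'H-[3,3'-bichromene]-2,2'-dione (trans,trans isomer), via pentahydroxyphenyl acid 9 (not isolated)
Conditions: BBr3 (14 equiv), CH2Cl2, −78 → 0 °C; degassed H2O; then CF3CO2H/CH2Cl2 (1:9), rt, Ar
Reagents that add atoms: none
Why: BBr3 cleaves the five aryl methyl ethers (Lewis-acid ether cleavage) and an ortho-hydroxyl of the freed pentahydroxyphenyl ring then closes ring B by acid-catalysed lactonisation; no stereocentre is formed, C4 and C4' are untouched, and any drift at C3/C3' is irrelevant because both are reset in step 5.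

**Step 5**
Reactants: 10 trans,trans bis-lactone
Product: 12 (3S,3'S,4R,4'R)-5,5',6',7,7',8'-hexahydroxy-4,4'-bis(4-hydroxyphenyl)-3,3',4,4'-tetrahydro-2H,2'H-[3,3'-bichromene]-2,2'-dione (target, cis,cis isomer), via decakis(trimethylsilyl) bis(ketene acetal) 11 (not isolated)
Conditions: Me3SiOTf (14 equiv), Et3N (16 equiv), CH2Cl2, 0 °C → rt; then AcOH (30 equiv)/MeOH, −78 → 0 °C; aq citric acid, Ar
Reagents that add atoms: none
Why: Proposed new method: soft enolisation silylates the eight phenols and turns both aryl lactones into silyl ketene acetals (erasing C3 and C3'), and protonation of each 2-silyloxy-4H-chromene at C3 occurs on the face opposite the pseudo-axial C4 aryl group, so each C3 substituent ends up cis to that aryl (3S,3'S) while C4 and C4' stay R; the closest known reaction types are silyl ketene acetal formation from lactones and Zimmerman-type kinetic protonation of cyclic enol derivatives to the less stable cis isomer.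

**Compound list**
1 | p-coumaric acid, (E)-3-(4-hydroxyphenyl)prop-2-enoic acid | OC(=O)/C=C/c1ccc(O)cc1 | starting material
2 | rac-(3R*,3aR*,6R*,6aR*)-3,6-bis(4-hydroxyphenyl)tetrahydrofuro[3,4-c]furan-1,4-dione (racemate, both enantiomers written) | O=C1O[C@H](c2ccc(O)cc2)[C@H]3C(=O)O[C@H](c2ccc(O)cc2)[C@@H]13.O=C1O[C@@H](c2ccc(O)cc2)[C@@H]3C(=O)O[C@@H](c2ccc(O)cc2)[C@H]13 | intermediate
3 | (3S,3aS,6S,6aS)-3,6-bis(4-hydroxyphenyl)tetrahydrofuro[3,4-c]furan-1,4-dione | O=C1O[C@H](c2ccc(O)cc2)[C@H]3C(=O)O[C@H](c2ccc(O)cc2)[C@@H]13 | intermediate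
4 | 1,2,3,4,5-pentamethoxybenzene | COc1cc(OC)c(OC)c(OC)c1OC | starting material
5 | phloroglucinol (benzene-1,3,5-triol) | Oc1cc(O)cc(O)c1 | starting material
6 | (2S,3S,4R)-2-(4-hydroxyphenyl)-4-[(R)-(4-hydroxyphenyl)(pentamethoxyphenyl)methyl]-5-oxooxolane-3-carboxylic acid | O=C1O[C@H](c2ccc(O)cc2)[C@@H](C(=O)O)[C@H]1[C@H](c1ccc(O)cc1)c1c(OC)c(OC)c(OC)c(OC)c1OC | intermediate (not isolated)
7 | (2R,3R)-2-[(R)-(4-hydroxyphenyl)(pentamethoxyphenyl)methyl]-3-[(R)-(4-hydroxyphenyl)(2,4,6-trihydroxyphenyl)methyl]butanedioic acid | OC(=O)[C@H]([C@H](c1ccc(O)cc1)c1c(O)cc(O)cc1O)[C@H](C(=O)O)[C@H](c1ccc(O)cc1)c1c(OC)c(OC)c(OC)c(OC)c1OC | intermediate (not isolated)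
8 | (2R,3R)-2-[(3R,4R)-5,7-dihydroxy-4-(4-hydroxyphenyl)-2-oxo-3,4-dihydro-2H-chromen-3-yl]-3-(4-hydroxyphenyl)-3-(pentamethoxyphenyl)propanoic acid | O=C1Oc2cc(O)cc(O)c2[C@@H](c2ccc(O)cc2)[C@@H]1[C@H](C(=O)O)[C@H](c1ccc(O)cc1)c1c(OC)c(OC)c(OC)c(OC)c1OC | intermediate
9 | (2R,3R)-2-[(3R,4R)-5,7-dihydroxy-4-(4-hydroxyphenyl)-2-oxo-3,4-dihydro-2H-chromen-3-yl]-3-(4-hydroxyphenyl)-3-(pentahydroxyphenyl)propanoic acid | O=C1Oc2cc(O)cc(O)c2[C@@H](c2ccc(O)cc2)[C@@H]1[C@H](C(=O)O)[C@H](c1ccc(O)cc1)c1c(O)c(O)c(O)c(O)c1O | intermediate (not isolated)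
10 | (3R,3'R,4R,4'R)-5,5',6',7,7',8'-hexahydroxy-4,4'-bis(4-hydroxyphenyl)-3,3',4,4'-tetrahydro-2H,2'H-[3,3'-bichromene]-2,2'-dione (trans,trans) | O=C1Oc2cc(O)cc(O)c2[C@@H](c2ccc(O)cc2)[C@@H]1[C@@H]1C(=O)Oc2c(O)c(O)c(O)c(O)c2[C@H]1c1ccc(O)cc1 | intermediate
11 | (4R,4'R)-2,2',5,5',6',7,7',8'-octakis(trimethylsilyloxy)-4,4'-bis[4-(trimethylsilyloxy)phenyl]-4H,4'H-3,3'-bichromene | C[Si](C)(C)OC1Oc2cc(O[Si](C)(C)C)cc(O[Si](C)(C)C)c2[C@@H](c2ccc(O[Si](C)(C)C)cc2)C=1C1=C(O[Si](C)(C)C)Oc2c(O[Si](C)(C)C)c(O[Si](C)(C)C)c(O[Si](C)(C)C)c(O[Si](C)(C)C)c2[C@H]1c1ccc(O[Si](C)(C)C)cc1 | intermediate (not isolated)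
12 | (3S,3'S,4R,4'R)-5,5',6',7,7',8'-hexahydroxy-4,4'-bis(4-hydroxyphenyl)-3,3',4,4'-tetrahydro-2H,2'H-[3,3'-bichromene]-2,2'-dione (cis,cis) | O=C1Oc2cc(O)cc(O)c2[C@@H](c2ccc(O)cc2)[C@H]1[C@H]1C(=O)Oc2c(O)c(O)c(O)c(O)c2[C@H]1c1ccc(O)cc1 | target

**Step count and risks**
Total steps: 5. Longest linear sequence: 5 (1 → 2 → 3 → 8 → 10 → 12).

The three steps most likely to fail:

Step 3. Risks: statistical double arylation by 4, slow capture by the hindered arene (elimination to the cinnamate instead), and poor 1,2-induction. The fallback sets out from 3 and comes back at 8. The two C–C bonds are made in separate operations and the second one intramolecularly. 3 (3 equiv) is treated with 4 (1 equiv) under the same acid conditions and the reaction is stopped at the mono-adduct. Acid 6 is separated from neutral 3 (recycled) by bicarbonate extraction. The free carboxyl of 6 is then esterified with 5 (10 equiv, N,N'-diisopropylcarbodiimide, 4-(dimethylamino)pyridine cat., THF) to 3,5-dihydroxyphenyl (2S,3S,4R)-2-(4-hydroxyphenyl)-4-[(R)-(4-hydroxyphenyl)(pentamethoxyphenyl)methyl]-5-oxooxolane-3-carboxylate F3. CF3SO3H in HFIP ionises the remaining benzylic lactone of F3, and the ester-tethered phloroglucinol ring closes ring A by a six-membered intramolecular Friedel–Crafts alkylation. The tether fixes which arene goes where, and the allylic-strain-controlled transition state (H eclipsed with the quinone methide, bulky carbon anti to the forming bond) gives the same R centre, so 8 is obtained directly.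

Step 5. Risks: incomplete double enolisation, low facial selectivity, or re-equilibration to the trans isomers during desilylation. The fallback sets out from 10 and comes back at 12. 10 is converted with TBSCl (12 equiv) and imidazole in DMF into the octakis(tert-butyldimethylsilyl) ether of 10 F4. F4 is deprotonated with LiN(SiMe3)2 (2.5 equiv, THF/DMPU, −78 °C) to the bis-lithium enolate, which is quenched at −78 °C with 2,6-di-tert-butyl-4-methylphenol as a bulky proton donor (repeated once if mono-epimer remains), giving the octakis(tert-butyldimethylsilyl) ether of 12 F5. HF·pyridine in THF at 0 °C then frees 12 under non-basic conditions.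

Step 1. Risks: 8–5 and 8–O–4 coupling or polymerisation outweighing the 8–8' dilactone. The fallback sets out from 1 and comes back at 2. 1 is hydrogenated (H2, Pd/C, EtOH) to 3-(4-hydroxyphenyl)propanoic acid F1. Its trianion (LiN(i-Pr)2, 3.3 equiv, THF/DMPU, −78 → 0 °C) is coupled oxidatively with I2 (0.5 equiv, inverse addition at −78 °C) to rac-(2R*,3R*)-2,3-bis(4-hydroxybenzyl)butanedioic acid F2, freed from the meso isomer by crystallisation. DDQ (2.2 equiv, dioxane, rt) dehydrogenates both p-hydroxybenzylic positions of F2 to p-quinone methides, which the carboxylic acids trap to give 2.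

Further compounds
F1 | step 1 | 3-(4-hydroxyphenyl)propanoic acid | OC(=O)CCc1ccc(O)cc1
F2 | step 1 | rac-(2R*,3R*)-2,3-bis(4-hydroxybenzyl)butanedioic acid (racemate, both enantiomers written) | OC(=O)[C@@H](Cc1ccc(O)cc1)[C@H](Cc1ccc(O)cc1)C(=O)O.OC(=O)[C@H](Cc1ccc(O)cc1)[C@@H](Cc1ccc(O)cc1)C(=O)O
F3 | step 3 | 3,5-dihydroxyphenyl (2S,3S,4R)-2-(4-hydroxyphenyl)-4-[(R)-(4-hydroxyphenyl)(pentamethoxyphenyl)methyl]-5-oxooxolane-3-carboxylate | O=C1O[C@H](c2ccc(O)cc2)[C@@H](C(=O)Oc2cc(O)cc(O)c2)[C@H]1[C@H](c1ccc(O)cc1)c1c(OC)c(OC)c(OC)c(OC)c1OC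
F4 | step 5 | octakis(tert-butyldimethylsilyl) ether of 10, (3R,3'R,4R,4'R) | O=C1Oc2cc(O[Si](C)(C)C(C)(C)C)cc(O[Si](C)(C)C(C)(C)C)c2[C@@H](c2ccc(O[Si](C)(C)C(C)(C)C)cc2)[C@@H]1[C@@H]1C(=O)Oc2c(O[Si](C)(C)C(C)(C)C)c(O[Si](C)(C)C(C)(C)C)c(O[Si](C)(C)C(C)(C)C)c(O[Si](C)(C)C(C)(C)C)c2[C@H]1c1ccc(O[Si](C)(C)C(C)(C)C)cc1
F5 | step 5 | octakis(tert-butyldimethylsilyl) ether of 12, (3S,3'S,4R,4'R) | O=C1Oc2cc(O[Si](C)(C)C(C)(C)C)cc(O[Si](C)(C)C(C)(C)C)c2[C@@H](c2ccc(O[Si](C)(C)C(C)(C)C)cc2)[C@H]1[C@H]1C(=O)Oc2c(O[Si](C)(C)C(C)(C)C)c(O[Si](C)(C)C(C)(C)C)c(O[Si](C)(C)C(C)(C)C)c(O[Si](C)(C)C(C)(C)C)c2[C@H]1c1ccc(O[Si](C)(C)C(C)(C)C)cc1
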